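## Structural features

The target is a germacranolide: a ten-membered carbocycle (C1–C10) trans-fused across C7–C8 to an α-methylene-γ-butyrolactone (C11, C12, C13, O8). The ring carries an exocyclic methylene on C10 (C14), a trisubstituted oxirane on C4–C5 (methyl C15 on C4) whose ring bonds C3–C4 and C5–C6 lie trans, an angelate ((Z)-2-methylbut-2-enoate) on O6 and a free allylic hydroxyl on C1. Five stereocentres are contiguous, C4 (R), C5 (R), C6 (S), C7 (R) and C8 (S); C1 (S) stands alone between the C10 methylene and the C2–C3 chain. Three groups are fragile: the α-methylene lactone (a Michael acceptor that can also translactonise to a free O6), the angelate (it isomerises to the tiglate under nucleophilic catalysis) and the trisubstituted epoxide (acid invites transannular attack by the C10 olefin). The real difficulty is the E-type epoxide: made by epoxidation it would need an E-cyclodecene, which is strained and poorly accessible by ring closure, and its oxygen must sit anti to the acylated C6 carbinol. The key step uses the fact that the O4–C4–C5 oxirane next to the C6–O bond is the Payne isomer of a cis C5–C6 oxirane next to a free C4 tertiary alcohol. That cis-epoxide comes from a Z-cyclodecene, the geometry that ring-closing metathesis of a ten-membered ring prefers. C1 has no stereochemical partner and needs reagent control.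

## Logic of the disconnections

40 ⇒ 39. Only the O1–H bond is changed (O1–Si). Keeping O1 silylated to the last step protects the allylic C1 carbinol during the oxidation that builds the lactone; the forward step must cleave a hindered secondary silyl ether without touching the epoxide, the angelate or the enoate.

39 ⇒ 36. The lactone C12–O8 bond is cut and C12 is lowered to the alcohol, giving the 2-methylene-1,4-diol. The seco form removes the Michael acceptor and the acyl group that a C6 alkoxide would attack, so the strongly basic key step becomes possible. The forward step must oxidise the primary allylic alcohol selectively and close onto O8 only.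

36 ⇒ 35. O8 and O12 are capped as 4-methoxybenzyl ethers. Ethers with no silicon cannot migrate to the C6 alkoxide, which sits 1,3-cis to O8 on the ring; the demand is a neutral oxidative deprotection that leaves the epoxide, ester and silyl ether alone.

35 ⇒ 30 + 32. The O4–C5 bond and the O6–acyl bond are cut; O4 becomes a free tertiary hydroxyl and C5–C6 carries a cis-epoxide. This converts the E-type epoxide and the acylated carbinol into a syn epoxy alcohol of a Z-cycloalkene. The forward step needs stereospecific inversion at C5 and acylation of the C6 alkoxide only.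

30 ⇒ 29. The two C–O bonds of the cis-epoxide are cut to the Z C5=C6 olefin. The C4 hydroxyl of 29 can direct the oxidant, so C5 and C6 are set from C4; the step must ignore the two 1,1-disubstituted olefins.

29 ⇒ 27. The C10=C14 bond is cut to the C10 ketone (and O4 is silylated). The methylene must come after ring closure, because an exocyclic olefin at C10 would close five- and six-membered rings with the vinyl groups. The forward olefination must be non-basic, since C1 is α and O8 is β to the carbonyl.

27 ⇒ 26. The C5=C6 bond is cut to two vinyl groups. This opens the ring to an acyclic chain whose stereocentres are all in place; the forward metathesis must close a ten-membered ring faster than it oligomerises and must give the Z olefin.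

26 ⇒ 25 ⇒ 23 ⇒ 22. The C10 carbonyl is masked as a thioacetal, the two silyl groups are removed and the C1–H bond is cut to the C1 ketone. C1 thus becomes the product of a reagent-controlled reduction of a ketone with one very large and one small flank; the tertiary O4 must be silylated before the C10 ketone appears, or it would form a hemiketal.

22 ⇒ 17 + 20. The C1–C10 bond is cut: C10 is an acyl-anion equivalent, C1 an acyl donor. The cut divides the chain into a C6–C14 piece and a C1–C5 piece that already holds C4; the forward step must acylate, not deprotonate, the lactone.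

20 ⇒ 19 ⇒ 18. The C1 carbonyl is traced to the trisubstituted olefin of 18, which supplies C1–C5, C15 and the C4 configuration. The demand is cleavage of the electron-rich olefin in the presence of the vinyl group.

17 ⇒ 13 + 14. The C9–C10 bond and the O8 ether bond are cut, leaving a terminal epoxide and the parent thioacetal. An unhindered carbanion opening a monosubstituted epoxide is the most dependable C–C bond formation available here; the alkoxide it frees must be etherified before any silyl chemistry.

13 ⇒ 11 ⇒ 10 ⇒ 9. The C9–O8 epoxide bond is cut to the 8,9-diol, the trityl group is restored on O9 and the O12 ether is removed. O12 has to be capped before the epoxide exists, since a free C12 alkoxide would open it in a five-membered mode; the forward steps need primary-over-secondary selectivity twice.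

9 ⇒ 8 ⇒ 5. C12 is raised back to the lactone carbonyl and the C11=C13 bond is cut. The lactone is the natural carrier of C8, O8, C11 and C12 and activates C11 for methylenation; the methylene must be introduced without strong base, because C7–H becomes vinylogously acidic.

5 ⇒ 4 ⇒ 2 ⇒ 1. The C6–C7 bond is cut (conjugate addition), the C7=C11 unsaturation is removed and O9 is freed. The C8 stereocentre of 1 then controls C7; the addition must occur anti to the protected hydroxymethyl group.

32 ⇒ 31. The anhydride C–O bond is cut to two molecules of 31, one supplying each acyl half; dehydration must not isomerise the Z olefin.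

## Other disconnections considered

Alternative 1: The cut is the C7–C11 bond, with the lactone ester bond already present as an O8 tether. In the forward step LiCl and DBU would generate a phosphonate-stabilised carbanion at C11, which opens a cis-6,7-epoxide at C7 with inversion (5-exo-tet) to give lactone A1 with a free C6 hydroxyl.
- In favour: one operation closes the lactone, fixes the trans C7/C8 relationship, frees O6 with defined configuration and leaves a phosphonate ready for olefination with formaldehyde; the 2-bromoallyl group on C8 prepares a chromium-mediated closure to C1.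
- Against: a stabilised phosphonoacetate anion is a weak nucleophile for an unactivated epoxide, 6-endo attack at C6 and base-induced epoxide isomerisation can compete, and A1 holds a free O6 beside an 8,12-lactone, which invites translactonisation. The ten-membered ring and the trans-4,5-epoxide at the quaternary C4 remain unsolved and would have to be made in the presence of the lactone.
- Comparison: in structure, both plans use a stereospecific intramolecular epoxide opening with inversion, so this alternative is the equal of the chosen plan. In step economy for the lactone it is the better: the chosen plan spends about five operations on reducing, protecting, deprotecting and re-oxidising the seco-lactone. In mechanism the chosen oxygen nucleophile is faster and reversible, so an equilibrium can be funnelled, whereas the carbon nucleophile is irreversible and sluggish. Overall the chosen plan is preferred because it solves the epoxide.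

Alternative 2: The cut is the C2–C3 bond, with C5–C10 re-formed, so the ten-membered ring comes from a six-membered one. In the forward step KH and 18-crown-6 would trigger an anionic oxy-Cope rearrangement of a 1,2-dialkenylcyclohexanol, and Me3SiCl would trap the enolate as A2.
- In favour: this is the most dependable entry to a ten-membered carbocycle. The chair transition state gives the E C4=C5 olefin stereospecifically, C6, C7 and C8 are set beforehand on a cyclohexane, and the regio-defined enol ether allows hydroxylation at C1 and later methylenation at C10.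
- Against: the trans-epoxide must come from epoxidation of the E olefin, with facial control by ring conformation only unless O6 is freed. C1 would be set on a mobile medium ring without a controlling neighbour. Germacra-1(10),4-dienes tend to undergo Cope rearrangement and acid-induced transannular cyclisation. The acetonide side chain on C7 needs several steps to become the α-methylene lactone.
- Comparison: on ring construction this alternative is the better, a pericyclic ring expansion against a medium-ring metathesis, which is the least certain step of the chosen plan. It is the equal in giving the E-type epoxide without any rearrangement. The chosen plan is better on the stereochemistry of C4, C5 and C6, which are relayed from C4 by a directed epoxidation and an SN2 step, and on C1, which is set by reagent control in an open chain. Step counts should be similar, since a pentasubstituted cyclohexanone must first be built.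

Alternative 3: The cuts are C9–C10 and O–C8 (retro-cycloaddition). In the forward step PhNCO and Et3N would dehydrate a primary nitro group at C10 to a nitrile oxide, which adds to the C8=C9 vinyl group and closes the carbocycle as the bridged isoxazoline A3.
- In favour: ring closure, the C8–O bond and a masked C10 ketone (after N–O cleavage) arise together. The trans-epoxide, O6 and O1 are set in the open chain by acyclic methods, and no thioacetal or metathesis is needed.
- Against: intramolecular nitrile oxide cycloaddition to a ten-membered ring has to beat dimerisation to furoxans and transannular strain. The configuration at C8 depends on facial selectivity in a medium-ring transition state. The silyloxy group on C1, β to the nitro carbon, can be eliminated by the amine base. N–O cleavage must spare the epoxide and gives a β-hydroxy ketone that is prone to dehydration.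
- Comparison: for the C8–C10 region this alternative is the better in step economy: one step replaces thioacetal alkylation, acylation, hydrolysis and ring closure. It is the equal in carrying a ketone at C10 for late methylenation. The chosen plan is better on C8, which is bought with the starting lactone, and on mechanism, since metathesis is reversible and settles on the Z olefin whereas the cycloaddition is kinetic and irreversible. The chosen plan is preferred.

Key step: step 20

Remark on the chemistry: germacrane numbering is used for all intermediates; 30 and 35 were compared atom by atom with 40 (they differ from each other only at C5, and 35 matches 40 at all six stereocentres, so no configuration had to be changed); O8 and O12 are carried as 4-methoxybenzyl (PMB) ethers because a silyl group on O8 would sit 1,3-cis to the C6 alkoxide of the key step and could migrate to it; 1, 14, 18 and 31 are assumed to be purchased as single isomers.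

## Route

Step 1
Reactants: 1 (R)-5-(hydroxymethyl)dihydrofuran-2(3H)-one
Product: 2 (R)-5-[(trityloxy)methyl]dihydrofuran-2(3H)-one
Conditions: TrCl, Et3N, DMAP (cat.), CH2Cl2, rt
Reagents that add atoms: trityl chloride, ClC(c1ccccc1)(c1ccccc1)c1ccccc1
Why: Tritylation of the primary alcohol; the bulky ether later shields one face of the butenolide and cannot migrate under base.

Step 2
Reactants: 2 (R)-5-[(trityloxy)methyl]dihydrofuran-2(3H)-one
Product: 4 (R)-5-[(trityloxy)methyl]furan-2(5H)-one, via C11 phenylselanyl lactone 3 (not isolated)
Conditions: LiN(i-Pr)2, THF, −78 °C; PhSeBr; then H2O2 (30% aq.), pyridine, CH2Cl2, 0 °C → rt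
Reagents that add atoms: none
Why: α-Selenenylation of the lactone enolate and selenoxide syn-elimination, the standard lactone-to-butenolide dehydrogenation; C8 is not involved.

Step 3
Reactants: 4 (R)-5-[(trityloxy)methyl]furan-2(5H)-one
Product: 5 (4S,5R)-4-vinyl-5-[(trityloxy)methyl]dihydrofuran-2(3H)-one
Conditions: CH2=CHMgBr, CuBr·SMe2 (cat.), THF, −78 °C; then H2O
Reagents that add atoms: vinylmagnesium bromide, C=C[Mg]Br
Why: Copper-catalysed 1,4-addition of the vinyl Grignard reagent; the nucleophile enters C7 anti to the trityloxymethyl group on C8, which sets C7 and the trans C6/C9 relationship.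

Step 4
Reactants: 5 (4S,5R)-4-vinyl-5-[(trityloxy)methyl]dihydrofuran-2(3H)-one
Product: 8 (4R,5R)-3-methylene-4-vinyl-5-[(trityloxy)methyl]dihydrofuran-2(3H)-one, via C11 dimethylaminomethyl lactone 6 (not isolated), via trimethylammonium iodide 7 (not isolated)
Conditions: LiN(i-Pr)2, THF, −78 °C; CH2=NMe2+ I−, −78 °C → rt; then MeI, MeOH, rt; then aq. NaHCO3, CH2Cl2, rt
Reagents that add atoms: Eschenmoser's salt (dimethylmethyleneiminium iodide), C=[N+](C)C.[I-]
Why: Mannich alkylation of the lactone enolate, N-methylation and β-elimination (Eschenmoser methylenation); the weak base in the last stage avoids deprotonation at C7, which is now vinylogously acidic.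

Step 5
Reactants: 8 (4R,5R)-3-methylene-4-vinyl-5-[(trityloxy)methyl]dihydrofuran-2(3H)-one
Product: 9 (2R,3R)-4-methylene-1-(trityloxy)-3-vinylpentane-2,5-diol
Conditions: i-Bu2AlH (4 equiv), CH2Cl2, −78 → 0 °C; aq. potassium sodium tartrate
Reagents that add atoms: none
Why: Hydride 1,2-reduction of the lactone through the lactol to the 2-methylene-1,4-diol; aluminium hydrides in a non-coordinating solvent attack the carbonyl of α-methylene lactones, not the olefin.

Step 6
Reactants: 9 (2R,3R)-4-methylene-1-(trityloxy)-3-vinylpentane-2,5-diol
Product: 10 (2R,3R)-5-(4-methoxybenzyloxy)-4-methylene-1-(trityloxy)-3-vinylpentan-2-ol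
Conditions: NaH (1.05 equiv), 4-methoxybenzyl chloride, n-Bu4NI (cat.), THF/DMF, −20 → 0 °C
Reagents that add atoms: 4-methoxybenzyl chloride, COc1ccc(CCl)cc1
Why: Williamson etherification; the primary allylic alkoxide should form and react faster than the C8 alkoxide, which is buried between C7 and the trityloxymethyl group.

Step 7
Reactants: 10 (2R,3R)-5-(4-methoxybenzyloxy)-4-methylene-1-(trityloxy)-3-vinylpentan-2-ol
Product: 11 (2R,3R)-5-(4-methoxybenzyloxy)-4-methylene-3-vinylpentane-1,2-diol
Conditions: TsOH·H2O (10 mol%), MeOH/CH2Cl2 (1:1), 0 °C → rt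
Reagents that add atoms: none
Why: Acid-catalysed solvolysis of the trityl ether, with the trityl cation trapped by methanol; the PMB ether and the olefins tolerate catalytic sulfonic acid at this temperature.

Step 8
Reactants: 11 (2R,3R)-5-(4-methoxybenzyloxy)-4-methylene-3-vinylpentane-1,2-diol
Product: 13 (R)-2-[(R)-2-[(4-methoxybenzyloxy)methyl]penta-1,4-dien-3-yl]oxirane, via C9 tosylate sodium alkoxide 12 (not isolated)
Conditions: NaH (2.5 equiv), N-tosylimidazole (1.05 equiv), THF, 0 °C → rt
Reagents that add atoms: none
Why: One-flask sulfonylation of the less hindered primary alkoxide and intramolecular Williamson closure (3-exo-tet) by the C8 alkoxide; the C8–O bond is not broken, so C8 keeps its configuration.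

Step 9
Reactants: 13 (R)-2-[(R)-2-[(4-methoxybenzyloxy)methyl]penta-1,4-dien-3-yl]oxirane; 14 1,3-dithiane
Product: 17 2-[(2S,3R)-2-(4-methoxybenzyloxy)-4-[(4-methoxybenzyloxy)methyl]-3-vinylpent-4-en-1-yl]-1,3-dithiane, via 2-lithio-1,3-dithiane 15 (not isolated), via C8 lithium alkoxide 16 (not isolated)
Conditions: 14, n-BuLi, THF, −30 °C; 13, −30 → 0 °C; then 4-methoxybenzyl bromide, n-Bu4NI (cat.), DMPU, 0 °C → rt
Reagents that add atoms: 4-methoxybenzyl bromide, COc1ccc(CBr)cc1
Why: Corey–Seebach umpolung: the unhindered dithianyl anion opens the monosubstituted epoxide at C9 (SN2), and the lithium alkoxide is benzylated in the same flask, so O8 carries an ether that cannot migrate.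

Step 10
Reactants: 18 (R)-linalool
Product: 19 (5R)-5-methyl-5-vinyltetrahydrofuran-2-ol (both anomers)
Conditions: O3, Sudan Red 7B (indicator), CH2Cl2/MeOH (5:1), −78 °C; then Me2S, −78 °C → rt
Reagents that add atoms: ozone, [O-][O+]=O
Why: Ozonolysis selective for the electron-rich trisubstituted olefin (indicator end-point) with reductive work-up; the γ-hydroxy aldehyde closes to the lactol and C4 is untouched.

Step 11
Reactants: 19 (5R)-5-methyl-5-vinyltetrahydrofuran-2-ol
Product: 20 (R)-5-methyl-5-vinyldihydrofuran-2(3H)-one
Conditions: TEMPO (10 mol%), PhI(OAc)2 (1.2 equiv), CH2Cl2, rt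
Reagents that add atoms: none
Why: Oxoammonium-mediated oxidation of a lactol to the lactone; the vinyl group and the quaternary centre are inert.

Step 12
Reactants: 17 2-[(2S,3R)-2-(4-methoxybenzyloxy)-4-[(4-methoxybenzyloxy)methyl]-3-vinylpent-4-en-1-yl]-1,3-dithiane; 20 (R)-5-methyl-5-vinyldihydrofuran-2(3H)-one
Product: 22 acyclic (4R,7R,8S) C1 ketone with the C10 1,3-dithiane, free C4 tertiary alcohol, O8 and O12 PMB ethers and vinyl groups on C4 and C7, via C10 lithio dithiane 21 (not isolated)
Conditions: t-BuLi (1.05 equiv), THF/HMPA (9:1), −78 °C, 10 min; 20, −78 → −40 °C; then H2O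
Reagents that add atoms: none
Why: Second stage of the Corey–Seebach sequence: lithiation of the 2-alkyl dithiane and acylation by the lactone; the tetrahedral adduct collapses to a tertiary alkoxide, and the ketone next to the quaternary carbon is too hindered for a second addition or for hemiketal formation.

Step 13
Reactants: 22 acyclic C1 ketone
Product: 23 acyclic (1S,4R,7R,8S) 1,4-diol with the C10 1,3-dithiane
Conditions: (R)-2-methyl-CBS-oxazaborolidine (0.3 equiv), catecholborane (2.5 equiv), toluene, −78 → −40 °C; then MeOH, H2O
Reagents that add atoms: none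
Why: Corey–Bakshi–Shibata reduction under reagent control: the quaternary dithianyl carbon is the large flank and the C2 methylene the small one, so the (R)-catalyst should give the (1S)-carbinol; catecholborane at low temperature does not hydroborate the olefins.

Step 14
Reactants: 23 acyclic (1S,4R,7R,8S) 1,4-diol
Product: 25 acyclic bis-silyl ether (O1 tert-butyldimethylsilyl, O4 trimethylsilyl) with the C10 1,3-dithiane, via O1 monosilyl ether 24 (not isolated)
Conditions: TBSOTf (1.1 equiv), 2,6-lutidine, CH2Cl2, −78 °C; then TMSOTf (1.5 equiv), −78 → 0 °C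
Reagents that add atoms: tert-butyldimethylsilyl triflate, CC(C)(C)[Si](C)(C)OS(=O)(=O)C(F)(F)F; trimethylsilyl triflate, C[Si](C)(C)OS(=O)(=O)C(F)(F)F
Why: Silyl triflate silylation: at −78 °C the bulky reagent should react with the secondary C1 hydroxyl only; the small one then caps the tertiary C4 hydroxyl so that it cannot add to the C10 ketone unmasked next.

Step 15
Reactants: 25 acyclic bis-silyl ether
Product: 26 acyclic (1S,4R,7R,8S) C10 ketone with O1 TBS, O4 TMS, O8 and O12 PMB and vinyl groups on C4 and C7
Conditions: MeI, CaCO3, MeCN/H2O (9:1), 45 °C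
Reagents that add atoms: water, O
Why: Alkylative thioacetal cleavage (S-methylation, hydrolysis of the sulfonium ion) under carbonate buffering; the neutral medium leaves the α-silyloxy stereocentre, the β-alkoxy ketone and the olefins alone.

Step 16
Reactants: 26 acyclic C10 ketone
Product: 27 (1S,4R,7R,8S,5Z)-cyclodec-5-en-10-one with O1 TBS, O4 TMS, O8 PMB and the C7 3-(4-methoxybenzyloxy)prop-1-en-2-yl group
Conditions: second-generation Grubbs catalyst (H2IMes)(PCy3)Cl2Ru=CHPh (10 mol%), 1,4-benzoquinone (20 mol%), toluene (1 mM), 80 °C
Reagents that add atoms: none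
Why: Ring-closing olefin metathesis of the two monosubstituted vinyl groups at high dilution; the reaction is reversible and the Z cyclodecene is the less strained isomer, the 1,1-disubstituted C11=C13 olefin is much slower, and with C10 still a carbonyl no five- or six-membered closure can compete.

Step 17
Reactants: 27 (5Z)-cyclodec-5-en-10-one
Product: 29 (1S,4R,7R,8S,5Z)-germacra-5,10(14),11(13)-trien-4-ol with O1 TBS, O8 and O12 PMB, via O4 trimethylsilyl triene 28 (not isolated)
Conditions: Cp2Ti(μ-Cl)(μ-CH2)AlMe2 (2 equiv), pyridine (cat.), THF/toluene, −40 → 0 °C; then K2CO3 (cat.), MeOH, rt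
Reagents that add atoms: Tebbe reagent Cp2Ti(μ-Cl)(μ-CH2)AlMe2 (drawn with the chloride on titanium and the Cl→Al bridge bond omitted), C[Al](C)C[Ti](Cl)(C1C=CC=C1)C1C=CC=C1
Why: Tebbe methylenation, a non-basic titanium alkylidene olefination that transfers the bridging CH2 to the C10 carbonyl and should neither epimerise C1 nor eliminate the β-alkoxy group; carbonate-catalysed methanolysis then removes only the labile trimethylsilyl ether.

Step 18
Reactants: 29 (5Z)-germacra-5,10(14),11(13)-trien-4-ol
Product: 30 (1S,4R,5S,6S,7R,8S)-5,6-epoxygermacra-10(14),11(13)-dien-4-ol with O1 TBS, O8 and O12 PMB (cis-epoxide syn to O4)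
Conditions: VO(acac)2 (5 mol%), t-BuOOH (1.5 equiv, in decane), CH2Cl2, 0 °C → rt
Reagents that add atoms: tert-butyl hydroperoxide, CC(C)(C)OO
Why: Hydroxyl-directed epoxidation: the vanadate ester of O4 delivers oxygen to the face of the Z olefin on which it sits, setting C5 and C6 from C4; the ring bonds at C4 and C7 point to the other face, and the two exocyclic methylenes have no free allylic hydroxyl.

Step 19
Reactants: 31 angelic acid (two molecules for each molecule of 32)
Product: 32 angelic anhydride
Conditions: N,N'-dicyclohexylcarbodiimide (0.5 equiv relative to 31), CH2Cl2, 0 °C → rt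
Reagents that add atoms: angelic acid (the second molecule of 31, which supplies the second acyl group), C/C=C(/C)C(=O)O
Why: Carbodiimide dehydration: one molecule of 31 adds to the carbodiimide to give the O-acylisourea, which a second molecule of 31 attacks to give the symmetrical anhydride and the urea; no nucleophilic catalyst is present, so the Z olefin geometry should be kept.

Step 20
Reactants: 30 cis-5,6-epoxy C4 tertiary alcohol; 32 angelic anhydride
Product: 35 (1S,4R,5R,6S,7R,8S)-4,5-epoxygermacra-10(14),11(13)-dien-6-yl angelate with O1 TBS, O8 and O12 PMB, via C4 sodium alkoxide 33 (not isolated), via C6 sodium alkoxide 34 (not isolated)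
Conditions: NaH (1.3 equiv), THF, 0 °C → rt, 1 h; then 32 (1.5 equiv), −20 → 0 °C
Reagents that add atoms: none
Why: NaH deprotonates the tertiary C4 hydroxyl, and the alkoxide attacks C5 from the side opposite the C5–O bond of the cis-epoxide, closing the new oxirane in a 3-exo-tet mode as the old one opens; this is the Payne rearrangement of a 2,3-epoxy alcohol run under aprotic conditions. C5 is inverted (S to R) by the backside displacement while C4 and C6 keep their oxygen atoms and configurations, and the antiperiplanar O4–C4–C5–O arrangement places C3 and C6 on opposite sides of the new ring, which is the trans (E-type) epoxide. Alkoxides 33 and 34 interconvert, and 34 should dominate because it pairs the more substituted trans oxirane with the less hindered secondary alkoxide. The anhydride is added only after equilibration and at low temperature, where the secondary alkoxide is acylated much faster than the tertiary one, so both isomers should drain to 35 by kinetic trapping of a mobile equilibrium. Acylation of an alkoxide by the anhydride needs no nucleophilic catalyst, which protects the Z geometry of the angelate. The step needs acylation at O6 only and no group migration: O8 and O12 carry ethers that cannot move to the 1,3-cis C6 alkoxide, the lactone is absent so neither translactonisation nor conjugate addition is possible, and the remote O1 group is the slow-migrating tert-butyldimethylsilyl ether.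

Step 21
Reactants: 35 4,5-epoxy 6-angelate with O8 and O12 PMB
Product: 36 (1S,4R,5R,6S,7R,8S)-4,5-epoxy-8,12-dihydroxygermacra-10(14),11(13)-dien-6-yl angelate with O1 TBS
Conditions: DDQ (3 equiv), CH2Cl2/pH 7 phosphate buffer (10:1), 0 °C → rt
Reagents that add atoms: none
Why: Oxidative cleavage of both PMB ethers (benzylic hydride abstraction, hydrolysis of the oxocarbenium ion) under buffered neutral conditions that should spare the epoxide, the angelate and the silyl ether.

Step 22
Reactants: 36 8,12-diol
Product: 39 O1-TBS ether of the target lactone, via C12 enal 37 (not isolated), via C12 lactol 38 (not isolated)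
Conditions: TEMPO (0.3 equiv), PhI(OAc)2 (3 equiv), CH2Cl2, rt
Reagents that add atoms: none
Why: Oxoammonium oxidation selective for the primary allylic alcohol gives the enal, which the C8 hydroxyl captures as the lactol, and a second oxidation gives the lactone; O1 is silylated and O6 acylated, so only the 8,12-lactone can form.

Step 23
Reactants: 39 O1-TBS ether of the target lactone
Product: 40 target, (1S,4R,5R,6S,7R,8S)-4,5-epoxy-1-hydroxy-12-oxo-8,12-epoxygermacra-10(14),11(13)-dien-6-yl angelate
Conditions: HF·pyridine, pyridine, THF, 0 °C → rt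
Reagents that add atoms: none
Why: Fluoride cleavage of the Si–O bond under pyridine buffering, mild enough for the epoxide, the angelate and the α-methylene lactone.

## Compound list

1 | (R)-5-(hydroxymethyl)dihydrofuran-2(3H)-one | O=C1CC[C@H](CO)O1 | starting material
2 | (R)-5-[(trityloxy)methyl]dihydrofuran-2(3H)-one | O=C1CC[C@H](COC(c2ccccc2)(c2ccccc2)c2ccccc2)O1 | intermediate
3 | (5R)-3-(phenylselanyl)-5-[(trityloxy)methyl]dihydrofuran-2(3H)-one (C3 epimers) | O=C1C([Se]c2ccccc2)C[C@H](COC(c2ccccc2)(c2ccccc2)c2ccccc2)O1 | intermediate
4 | (R)-5-[(trityloxy)methyl]furan-2(5H)-one | O=C1C=C[C@H](COC(c2ccccc2)(c2ccccc2)c2ccccc2)O1 | intermediate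
5 | (4S,5R)-4-vinyl-5-[(trityloxy)methyl]dihydrofuran-2(3H)-one | O=C1C[C@@H](C=C)[C@H](COC(c2ccccc2)(c2ccccc2)c2ccccc2)O1 | intermediate
6 | 3-[(dimethylamino)methyl] derivative of 5 (C3 epimers) | O=C1C(CN(C)C)[C@@H](C=C)[C@H](COC(c2ccccc2)(c2ccccc2)c2ccccc2)O1 | intermediate
7 | trimethylammonium iodide from 6 | O=C1C(C[N+](C)(C)C)[C@@H](C=C)[C@H](COC(c2ccccc2)(c2ccccc2)c2ccccc2)O1.[I-] | intermediate
8 | (4R,5R)-3-methylene-4-vinyl-5-[(trityloxy)methyl]dihydrofuran-2(3H)-one | O=C1C(=C)[C@@H](C=C)[C@H](COC(c2ccccc2)(c2ccccc2)c2ccccc2)O1 | intermediate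
9 | (2R,3R)-4-methylene-1-(trityloxy)-3-vinylpentane-2,5-diol | C=C(CO)[C@@H](C=C)[C@@H](O)COC(c1ccccc1)(c1ccccc1)c1ccccc1 | intermediate
10 | (2R,3R)-5-(4-methoxybenzyloxy)-4-methylene-1-(trityloxy)-3-vinylpentan-2-ol | C=C(COCc1ccc(OC)cc1)[C@@H](C=C)[C@@H](O)COC(c1ccccc1)(c1ccccc1)c1ccccc1 | intermediate
11 | (2R,3R)-5-(4-methoxybenzyloxy)-4-methylene-3-vinylpentane-1,2-diol | C=C(COCc1ccc(OC)cc1)[C@@H](C=C)[C@@H](O)CO | intermediate
12 | sodium alkoxide of the primary (C9) 4-toluenesulfonate of 11 | C=C(COCc1ccc(OC)cc1)[C@@H](C=C)[C@@H]([O-])COS(=O)(=O)c1ccc(C)cc1.[Na+] | intermediate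
13 | (R)-2-[(R)-2-[(4-methoxybenzyloxy)methyl]penta-1,4-dien-3-yl]oxirane | C=C(COCc1ccc(OC)cc1)[C@@H](C=C)[C@@H]1CO1 | intermediate
14 | 1,3-dithiane | C1CSCSC1 | starting material
15 | 2-lithio-1,3-dithiane | [Li]C1SCCCS1 | intermediate
16 | lithium (2S,3R)-1-(1,3-dithian-2-yl)-4-[(4-methoxybenzyloxy)methyl]-3-vinylpent-4-en-2-olate | C=C(COCc1ccc(OC)cc1)[C@@H](C=C)[C@@H]([O-])CC1SCCCS1.[Li+] | intermediate
17 | 2-[(2S,3R)-2-(4-methoxybenzyloxy)-4-[(4-methoxybenzyloxy)methyl]-3-vinylpent-4-en-1-yl]-1,3-dithiane | C=C(COCc1ccc(OC)cc1)[C@@H](C=C)[C@@H](OCc1ccc(OC)cc1)CC1SCCCS1 | intermediate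
18 | (R)-linalool | CC(C)=CCC[C@@](C)(O)C=C | starting material
19 | (5R)-5-methyl-5-vinyltetrahydrofuran-2-ol (both anomers) | OC1CC[C@](C)(C=C)O1 | intermediate
20 | (R)-5-methyl-5-vinyldihydrofuran-2(3H)-one | O=C1CC[C@](C)(C=C)O1 | intermediate
21 | 2-lithio derivative of 17 | C=C(COCc1ccc(OC)cc1)[C@@H](C=C)[C@@H](OCc1ccc(OC)cc1)CC1([Li])SCCCS1 | intermediate
22 | acyclic (4R,7R,8S) C1 ketone: C10 1,3-dithiane, C4 tertiary alcohol, O8 and O12 PMB, vinyl on C4 and C7 | C=C(COCc1ccc(OC)cc1)[C@@H](C=C)[C@@H](OCc1ccc(OC)cc1)CC1(SCCCS1)C(=O)CC[C@@](C)(O)C=C | intermediate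
23 | acyclic (1S,4R,7R,8S) 1,4-diol with C10 1,3-dithiane | C=C(COCc1ccc(OC)cc1)[C@@H](C=C)[C@@H](OCc1ccc(OC)cc1)CC1(SCCCS1)[C@@H](O)CC[C@@](C)(O)C=C | intermediate
24 | O1 tert-butyldimethylsilyl ether of 23 (C4 hydroxyl free) | C=C(COCc1ccc(OC)cc1)[C@@H](C=C)[C@@H](OCc1ccc(OC)cc1)CC1(SCCCS1)[C@@H](O[Si](C)(C)C(C)(C)C)CC[C@@](C)(O)C=C | intermediate
25 | O1 tert-butyldimethylsilyl, O4 trimethylsilyl ether of 23 | C=C(COCc1ccc(OC)cc1)[C@@H](C=C)[C@@H](OCc1ccc(OC)cc1)CC1(SCCCS1)[C@@H](O[Si](C)(C)C(C)(C)C)CC[C@@](C)(O[Si](C)(C)C)C=C | intermediate
26 | acyclic (1S,4R,7R,8S) C10 ketone: O1 TBS, O4 TMS, O8 and O12 PMB, vinyl on C4 and C7 | C=C(COCc1ccc(OC)cc1)[C@@H](C=C)[C@@H](OCc1ccc(OC)cc1)CC(=O)[C@@H](O[Si](C)(C)C(C)(C)C)CC[C@@](C)(O[Si](C)(C)C)C=C | intermediate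
27 | (1S,4R,7R,8S,5Z)-cyclodec-5-en-10-one: O1 TBS, O4 TMS, O8 PMB, C7 3-(4-methoxybenzyloxy)prop-1-en-2-yl | C=C(COCc1ccc(OC)cc1)[C@@H]1[C@@H](OCc2ccc(OC)cc2)CC(=O)[C@@H](O[Si](C)(C)C(C)(C)C)CC[C@@](C)(O[Si](C)(C)C)/C=C\1 | intermediate
28 | (1S,4R,7R,8S,5Z)-germacra-5,10(14),11(13)-triene: O1 TBS, O4 TMS, O8 and O12 PMB | C=C(COCc1ccc(OC)cc1)[C@@H]1[C@@H](OCc2ccc(OC)cc2)CC(=C)[C@@H](O[Si](C)(C)C(C)(C)C)CC[C@@](C)(O[Si](C)(C)C)/C=C\1 | intermediate
29 | (1S,4R,7R,8S,5Z)-germacra-5,10(14),11(13)-trien-4-ol: O1 TBS, O8 and O12 PMB | C=C(COCc1ccc(OC)cc1)[C@@H]1[C@@H](OCc2ccc(OC)cc2)CC(=C)[C@@H](O[Si](C)(C)C(C)(C)C)CC[C@@](C)(O)/C=C\1 | intermediate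
30 | (1S,4R,5S,6S,7R,8S)-5,6-epoxygermacra-10(14),11(13)-dien-4-ol: O1 TBS, O8 and O12 PMB (cis-epoxide syn to O4) | C=C(COCc1ccc(OC)cc1)[C@@H]1[C@@H](OCc2ccc(OC)cc2)CC(=C)[C@@H](O[Si](C)(C)C(C)(C)C)CC[C@@](C)(O)[C@H]2O[C@@H]12 | intermediate
31 | angelic acid ((Z)-2-methylbut-2-enoic acid) | C/C=C(/C)C(=O)O | starting material
32 | angelic anhydride | C/C=C(/C)C(=O)OC(=O)/C(C)=C\C | intermediate
33 | sodium C4 alkoxide of 30 | C=C(COCc1ccc(OC)cc1)[C@@H]1[C@@H](OCc2ccc(OC)cc2)CC(=C)[C@@H](O[Si](C)(C)C(C)(C)C)CC[C@@](C)([O-])[C@H]2O[C@@H]12.[Na+] | intermediate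
34 | sodium C6 alkoxide of the trans-4,5-epoxide (Payne isomer of 33) | C=C(COCc1ccc(OC)cc1)[C@@H]1[C@@H](OCc2ccc(OC)cc2)CC(=C)[C@@H](O[Si](C)(C)C(C)(C)C)CC[C@@]2(C)O[C@@H]2[C@H]1[O-].[Na+] | intermediate
35 | (1S,4R,5R,6S,7R,8S)-4,5-epoxygermacra-10(14),11(13)-dien-6-yl angelate: O1 TBS, O8 and O12 PMB | C=C(COCc1ccc(OC)cc1)[C@@H]1[C@@H](OCc2ccc(OC)cc2)CC(=C)[C@@H](O[Si](C)(C)C(C)(C)C)CC[C@@]2(C)O[C@@H]2[C@H]1OC(=O)/C(C)=C\C | intermediate
36 | (1S,4R,5R,6S,7R,8S)-4,5-epoxy-8,12-dihydroxygermacra-10(14),11(13)-dien-6-yl angelate: O1 TBS | C=C(CO)[C@@H]1[C@@H](O)CC(=C)[C@@H](O[Si](C)(C)C(C)(C)C)CC[C@@]2(C)O[C@@H]2[C@H]1OC(=O)/C(C)=C\C | intermediate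
37 | C12 enal (C8 hydroxyl free) from 36 | C=C(C=O)[C@@H]1[C@@H](O)CC(=C)[C@@H](O[Si](C)(C)C(C)(C)C)CC[C@@]2(C)O[C@@H]2[C@H]1OC(=O)/C(C)=C\C | intermediate
38 | C12 lactol (8,12-hemiacetal, C12 epimers) | C=C1C(O)O[C@H]2CC(=C)[C@@H](O[Si](C)(C)C(C)(C)C)CC[C@@]3(C)O[C@@H]3[C@@H](OC(=O)/C(C)=C\C)[C@H]12 | intermediate
39 | O1 tert-butyldimethylsilyl ether of the target | C=C1C(=O)O[C@H]2CC(=C)[C@@H](O[Si](C)(C)C(C)(C)C)CC[C@@]3(C)O[C@@H]3[C@@H](OC(=O)/C(C)=C\C)[C@H]12 | intermediate
40 | CNP0104965.3, (1S,4R,5R,6S,7R,8S)-4,5-epoxy-1-hydroxy-12-oxo-8,12-epoxygermacra-10(14),11(13)-dien-6-yl angelate | C=C1C(=O)O[C@H]2CC(=C)[C@@H](O)CC[C@@]3(C)O[C@@H]3[C@@H](OC(=O)/C(C)=C\C)[C@H]12 | target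

## Step count and least certain steps

Total: 23 steps. Longest linear sequence: 20 steps (steps 1–9, 12–18 and 20–23, from 1 to 40); steps 10–11 and step 19 are side branches.

Step 20 (key step). The most likely failure is incomplete Payne equilibration in the aprotic medium, so that the anhydride meets the unrearranged tertiary alkoxide, or slow reversal during acylation that lowers the selectivity. Fallback: set out from 30 and equilibrate it in a protic medium (aq. NaOH, t-BuOH, rt), where epoxide migration is fast and nothing can be acylated. Isolate the free trans-4,5-epoxy C6 alcohol F1 and recycle recovered 30. Deprotonate F1 with LiN(SiMe3)2 in THF at −78 °C, where the reverse migration should be frozen, and add 32. This returns to the route at 35.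

Step 16. The most likely failure is oligomerisation by intermolecular metathesis outrunning closure of the medium ring, made worse by slow reaction at the vinyl group beside the silylated quaternary carbinol. Fallback: set out from 23, stop the silylation of step 14 at the monosilyl ether 24 and close the ring at this stage. The free tertiary allylic hydroxyl should speed up metathesis at C5, and the quaternary thioacetal carbon gives a gem-disubstituent bias. The same ruthenium catalyst at high dilution should give the cyclic Z-olefin dithiane F2. Trimethylsilylation of O4 (TMSOTf, 2,6-lutidine) gives the O4 trimethylsilyl ether F3, and alkylative thioacetal cleavage (MeI, CaCO3, aq. MeCN) returns to the route at 27.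

Step 12. The most likely failure is proton transfer from the α-methylene of lactone 20 to the hindered carbanion 21 (enolisation), which returns 17. Fallback: set out from 17 and lactol 19. Convert 19 into its magnesium alkoxide with i-PrMgCl (1 equiv) and add it to 21; addition to the open hydroxy aldehyde form should give the C1 carbinol F4 as a mixture of C1 epimers. Oxidation of the secondary alcohol (Dess–Martin periodinane, NaHCO3, CH2Cl2; the tertiary hydroxyl is inert) returns to the route at 22.

Step 17. The most likely failure is that the bulky titanium methylidene does not add to the C10 carbonyl, which is flanked by the C1 silyloxy group inside the medium ring, so that enolisation or decomposition takes over. Fallback (Peterson olefination): set out from 27 and add the small nucleophile Me3SiCH2Li in the presence of CeCl3 (THF, −78 °C) to give the β-hydroxysilane F5. Syn-elimination with KH (THF, 0 °C) returns to the route at 28, which is desilylated at O4 as in step 17.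

## Further compounds

F1 | step 20 | (1S,4R,5R,6S,7S,8S)-4,5-epoxygermacra-10(14),11(13)-dien-6-ol with O1 TBS, O8 and O12 PMB | C=C(COCc1ccc(OC)cc1)[C@@H]1[C@@H](OCc2ccc(OC)cc2)CC(=C)[C@@H](O[Si](C)(C)C(C)(C)C)CC[C@@]2(C)O[C@@H]2[C@H]1O
F2 | step 16 | (1S,4R,7R,8S,5Z)-cyclodec-5-ene with C10 1,3-dithiane, free C4 hydroxyl, O1 TBS, O8 PMB and the C7 3-(4-methoxybenzyloxy)prop-1-en-2-yl group | C=C(COCc1ccc(OC)cc1)[C@@H]1[C@@H](OCc2ccc(OC)cc2)CC2(SCCCS2)[C@@H](O[Si](C)(C)C(C)(C)C)CC[C@@](C)(O)/C=C\1
F3 | step 16 | O4 trimethylsilyl ether of F2 | C=C(COCc1ccc(OC)cc1)[C@@H]1[C@@H](OCc2ccc(OC)cc2)CC2(SCCCS2)[C@@H](O[Si](C)(C)C(C)(C)C)CC[C@@](C)(O[Si](C)(C)C)/C=C\1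
F4 | step 12 | acyclic (4R,7R,8S) 1,4-diol with C10 1,3-dithiane (C1 epimers) | C=C(COCc1ccc(OC)cc1)[C@@H](C=C)[C@@H](OCc1ccc(OC)cc1)CC1(SCCCS1)C(O)CC[C@@](C)(O)C=C
F5 | step 17 | C10 tertiary alcohol carrying the (trimethylsilyl)methyl group (C10 epimers), from 27 | C=C(COCc1ccc(OC)cc1)[C@@H]1[C@@H](OCc2ccc(OC)cc2)CC(O)(C[Si](C)(C)C)[C@@H](O[Si](C)(C)C(C)(C)C)CC[C@@](C)(O[Si](C)(C)C)/C=C\1
A1 | alternative 1 | trans-β,γ-disubstituted α-(diethoxyphosphoryl)-γ-butyrolactone with the 2-bromoallyl group on C8 and the free C6 hydroxyl (C11 epimers) | C=C(Br)C[C@@H]1OC(=O)C(P(=O)(OCC)OCC)[C@H]1[C@H](O)COCc1ccc(OC)cc1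
A2 | alternative 2 | ten-membered (4E)-dienyl trimethylsilyl enol ether (enol ether C1=C10) with O6 methoxymethyl, O8 PMB and the C11 diol acetonide | C1/C(C)=C/[C@@H](OCOC)[C@H](C2COC(C)(C)OC2)[C@@H](OCc2ccc(OC)cc2)C/C(O[Si](C)(C)C)=C/C1
A3 | alternative 3 | ten-membered carbocycle bridged by the isoxazoline C10=N–O–C8, with the trans-4,5-epoxide, O6 PMB, O1 TBS and the C11 diol acetonide | C1C2=NO[C@@H]1[C@@H](C3COC(C)(C)OC3)[C@H](OCc3ccc(OC)cc3)[C@H]3O[C@]3(C)CC[C@@H]2O[Si](C)(C)C(C)(C)C
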